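I read every flask at 2.0 min, so I ask which clocks run out before that moment, taking the shortest first.

| flask | starting material | reagent | protic impurity | temperature | remark | time |
|---|---|---|---|---|---|---|
| oak | 36 mM | 64.8 mM | 3.6 mM | 55 °C | run made earlier |  |
| ash | 36 mM | 43 mM | 3.6 mM | 70 °C | run made earlier |  |
| elm | 36 mM | 97 mM | 3.6 mM | 55 °C | run made earlier |  |
| violet | 36 mM | 64.8 mM | 3.60 mM | 70 °C | everything together at the start | 2.0 min |
| amber | 36 mM | 64.8 mM (fed, over 1.5 min) | 3.60 mM |  | the addition at 40 °C, then warmed to 70 °C; the feed brings no volume worth counting | 2.0 min |
| ochre | 36 mM | 64.8 mM | 3.60 mM |  | everything together at the start at 40 °C, warmed to 70 °C at 1.5 min | 2.0 min |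
| red | 36 mM (fed, over 1.5 min) | 64.8 mM | 3.60 mM | 70 °C | all else is in the flask from the start; the feed brings no volume worth counting | 2.0 min |
| grey | 36 mM | 64.8 mM (fed, over 1.5 min) | 3.60 mM | 70 °C | all else is in the flask from the start; the feed brings no volume worth counting | 2.0 min |

oak run (percent of the starting material charged)

| time / min | target / % |
|---|---|
| 0.333 | 13 |
| 0.417 | 16 |
| 0.667 | 19 |
| 1.00 | 27 |
| 2.00 | 33 |
| 3.00 | 39 |

ash run (percent of the starting material charged)

| time / s | target / % |
|---|---|
| 10.0 | 11 |
| 15.0 | 15 |
| 25.0 | 17 |
| 40.0 | 26 |
| 60.0 | 29 |
| 80.0 | 32 |
| 90.0 | 32 |

elm run (percent of the starting material charged)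

| time / min | target / % |
|---|---|
| 0.500 | 25 |
| 1.00 | 29 |
| 1.33 | 33 |
| 2.00 | 43 |
| 3.00 | 44 |

(each reading ± 1.5 percentage points)

- on the list of suspects stand: starting material + reagent -> target; starting material -> side product; 2 reagent -> self-condensation product; starting material + protic impurity -> quenched substrate

- which flask leads in amount of target, in percent of the starting material charged ("all alike" within 1.5 percentage points) (violet / amber / ochre / red / grey / all alike)
- how much target is there at the end, in percent of the starting material charged: violet
- how much target is there at the end, in percent of the starting material charged: amber
- how much target is there at the end, in percent of the starting material charged: ochre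
- how much target is there at the end, in percent of the starting material charged: red
- how much target is there at the end, in percent of the starting material charged: grey

1. In the ash run at 70 °C, the target stands at 17% after 25.0 s. That is half of its last reading, 32%. I read this bend as reagent dying by self-condensation, although other losses may sit in it too. The first half-life of a step that takes two reagent shortens as the reagent charge grows, so I scale this time by the charges. At the charge of violet it gives 0.276 min. This is my reagent's life: the time to half the last target reading of the ash run, scaled inversely with the reagent charge. It is a reading and carries the scatter.

2. The first ash reading is 11% at 10.0 s. Scaled to the same charge, that early speed would use up the starting material in 1.01 min. This pseudo-first-order time is longer than the reagent's life, so in violet the reagent thins while starting material remains.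

3. The feed lasts 1.5 min, which is 5.43 reagent's lives. Within one life, the feed in red has brought 6.64 mM of starting material, so the reagent mostly waits, and I expect red well behind violet.

4. Amber and ochre get 0.500 min at 70 °C, which is shorter than the pseudo-first-order time. I expect them behind violet too, with much starting material left. Grey I cannot place with this clock.

The forecast names grey as leader, with violet 39.5%, amber 36%, ochre 34.5%, red 16% and grey 44%. It argues that “Grey keeps reagent low, which suppresses the second-order loss”.

The flasks give violet 39.7%, amber 30.7%, ochre 32.4%, red 21.1% and grey 29.8%, so violet leads.

    starting material + reagent → target (k = 0.370 /M/s, Ea = 64.0 kJ/mol)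
    starting material → side product (k = 0.0100 /s, Ea = 88.0 kJ/mol)
    2 reagent → self-condensation product (k = 0.330 /M/s, Ea = 61.0 kJ/mol)
    starting material + protic impurity → quenched substrate (k = 4.50 /M/s, Ea = 60.0 kJ/mol)
    (constants at 70 °C)

In red, the self-condensation has half of its turnover up to 2.0 min behind it at 0.245 min, beside my reagent's life of 0.276 min, while the feed runs to 1.5 min. Taking that step away narrows the gap between violet and red from 19 percentage points to 6.6 points, the largest single effect, though it accounts for a part of the gap and not for the whole.

A neighbour like red holds 140 mM of starting material. The reagent's life counts reagent, so it stays 0.276 min, and one life now brings 25.8 mM of starting material. The neighbour makes 21.8 mM of target against 7.58 mM in red, though as a percentage of its charge that is 15.6%.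

(The data stem from a simulated flask with constants of no real substance; scatter was added.)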